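**Plan**
- Cuts (drimane-type numbering; C11 is the CH2 between C9 and pyranone C3′): first O–CHO and C8=CH2, then C11–C3′ (Michael retron) and C9=C11 (Mannich methylenation). After that come the two exocyclic bonds at C4 (enolate alkylations), and finally C4–C5 and C1–C10 together.
- Enabling feature: ring A (C10–C1–C2–C3–C4–C5) has its only oxygen at C3, 1,4 to the quaternary C10, and H-5 and CH3-10 lie on one face. Ring A is therefore a 2-silyloxybutadiene added suprafacially to the C5=C10 bond of a ring B enal, whose formyl carbon ends as CH3-10.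
- Ring order: ring B is bought as a mono-ketal and ring A is closed by the cycloaddition. The pyranone ring is made separately from dimethyl 3-oxopentanedioate and joined last through C11.
- In between, the silyl enol ether is oxidised to the C1-ene-3-one, which leaves C4 as the only enolisable carbon (prenyl first, then methyl). Ring A is then finished, and a temporary C6=C7 bond directs ring B chemistry to C9.
- Stereochemistry: C5/C10 are absolute from a chiral oxazaborolidinium catalyst and cis by suprafaciality. C4 (convex-face methylation), C3 (equatorial hydride delivery) and C9 (α-face protonation, equatorial product) follow from the folded cis-decalin.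

Key step: step 4

Convention: α is the decalin face that carries H-5 and the C10 substituent, β the opposite face. Primed locants belong to the pyranone (O1′, C2′ OMe, C3′, C4′=O, C5′ CO2Me, C6′ CH3).
Assumption: the ring B enal binds the boron catalyst in the formyl C–H···O mode known for acyclic 2-substituted enals, so the (R)-catalyst is taken to leave the Si face of C10 open. The (S)-catalyst is equally available if the sense is opposite.

**Step 1**
Reactants: 1 1,4-dioxaspiro[4.5]decan-7-one
Product: 2 1,4-dioxaspiro[4.5]dec-7-en-7-yl trifluoromethanesulfonate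
Conditions: LiN(iPr)2, THF, −78 °C; PhNTf2, −78 to 0 °C
Reagents that add atoms: N-phenylbis(trifluoromethanesulfonimide), O=S(=O)(N(c1ccccc1)S(=O)(=O)C(F)(F)F)C(F)(F)F
Why: Kinetic enolate formation and O-triflation: the bulky amide takes the proton from the open CH2 (future C5) and not from the neopentyl-like CH2 between carbonyl and ketal (future C9), which fixes the double bond at C5=C10 and avoids β-elimination of the ketal oxygen.

**Step 2**
Reactants: 2 1,4-dioxaspiro[4.5]dec-7-en-7-yl trifluoromethanesulfonate
Product: 3 1,4-dioxaspiro[4.5]dec-7-ene-7-carbaldehyde (ring B enal; C5=C10; formyl on C10; ketal at C8)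
Conditions: Pd(OAc)2 (5 mol %), dppp, CO (1 atm), Et3SiH, Et3N, DMF, 70 °C
Reagents that add atoms: carbon monoxide, [C-]#[O+]
Why: Palladium-catalysed reductive carbonylation of an enol triflate (oxidative addition to zerovalent palladium, CO insertion, hydride transfer from the silane) turns C–OTf into C–CHO without moving the double bond or touching the ketal.

**Step 3**
Reactants: 4 but-3-en-2-one
Product: 5 2-(triisopropylsilyloxy)buta-1,3-diene
Conditions: iPr3SiOTf, Et3N, CH2Cl2, 0 °C to rt
Reagents that add atoms: triisopropylsilyl trifluoromethanesulfonate, CC(C)[Si](OS(=O)(=O)C(F)(F)F)(C(C)C)C(C)C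
Why: Soft enolisation and O-silylation of a vinyl methyl ketone, which can enolise only toward its methyl group, gives the 2-silyloxydiene, and the bulky silyl group keeps it intact under acidic catalysis.

**Step 4**
Reactants: 3 1,4-dioxaspiro[4.5]dec-7-ene-7-carbaldehyde; 5 2-(triisopropylsilyloxy)buta-1,3-diene
Product: 6 cis-fused cycloadduct (C2=C3 triisopropylsilyl enol ether; 10α-CHO; 5α-H; C8 ethylene ketal)
Conditions: (R)-3,3-diphenyl-1-(2-methylphenyl)tetrahydro-1H,3H-pyrrolo[1,2-c][1,3,2]oxazaborole (20 mol %), HNTf2 (18 mol %), CH2Cl2, −78 to −40 °C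
Reagents that add atoms: none
Why: The protonated oxazaborolidine binds the formyl oxygen of 3 and lowers the enal LUMO, so the reaction runs as a concerted but asynchronous [4+2] in which the nucleophilic CH2 next to the silyloxy carbon of 5 leads at C5 and the vinyl terminus follows at C10. The closest known reaction type is the cationic-oxazaborolidine-catalysed Diels–Alder addition of 2-silyloxybutadienes and other simple dienes to 2-substituted and 2,3-disubstituted enals. Ring A is closed as a six-membered carbocycle by intermolecular [4+2] annulation, with the C4–C5 and C1–C10 bonds forming on one face of the ring B alkene. C5 and C10 therefore come out cis (suprafacial addition to a ring alkene), and their absolute configuration comes from the catalyst, whose aryl group covers the Re face of C10 in the formyl C–H···O bound complex and leaves the Si face open. The step needs regio-, peri- and face selectivity: the donor at C3 and the acceptor on C10 enforce the 1,4 orientation, and a diene with one bulky silyloxy donor and no 1-alkoxy group has little tendency to add across C=O or to transfer silicon in an aldol pathway. The endo or exo orientation creates no stereocentre here, and the dioxolane is expected to survive at these temperatures.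

**Step 5**
Reactants: 6 cis-fused cycloadduct
Product: 7 cis-fused C1-ene-3-one (10α-CHO; 5α-H; C8 ethylene ketal)
Conditions: Pd(OAc)2 (1.1 equiv), MeCN–DMSO, 40 °C
Reagents that add atoms: none
Why: Saegusa–Ito oxidation: divalent palladium replaces silicon at the enol ether, sits on C2 and leaves by β-hydride elimination of H-1, so the double bond from the cycloaddition becomes the C1-ene-3-one regiospecifically while the non-enolisable formyl group and both stereocentres are untouched.

**Step 6**
Reactants: 7 cis-fused C1-ene-3-one aldehyde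
Product: 8 10α-hydroxymethyl C1-ene-3-one (C8 ketal)
Conditions: NaBH4, CH2Cl2–MeOH, −78 °C; AcOH quench at −78 °C
Reagents that add atoms: none
Why: Chemoselective borohydride reduction: at −78 °C an aldehyde is reduced much faster than a conjugated ketone, and the cold acidic quench keeps the alkoxide from losing formaldehyde by vinylogous retro-aldol cleavage.

**Step 7**
Reactants: 8 10α-hydroxymethyl C1-ene-3-one
Product: 9 10α-(tosyloxymethyl) C1-ene-3-one (C8 ketal)
Conditions: TsCl, Et3N, DMAP (cat.), CH2Cl2, 0 °C to rt
Reagents that add atoms: p-toluenesulfonyl chloride, Cc1ccc(cc1)S(=O)(=O)Cl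
Why: Sulfonylation caps the hydroxyl that could fragment under base, carries no acidic α-hydrogen (unlike a mesylate), is sterically inert to enolates at its neopentyl carbon, and later serves as the leaving group for the deoxygenation.

**Step 8**
Reactants: 9 10α-(tosyloxymethyl) C1-ene-3-one; 10 prenyl bromide (1-bromo-3-methylbut-2-ene)
Product: 11 4-prenyl C1-ene-3-one (C4 epimers)
Conditions: LiN(iPr)2, THF, −78 °C; 10, −78 to −30 °C
Reagents that add atoms: none
Why: Kinetic α′-alkylation of an enone: C10 is quaternary, so γ-deprotonation is impossible and C4 is the only enolisable carbon, and the reactive allylic bromide alkylates it; the new C4 centre is erased in the next step.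

**Step 9**
Reactants: 11 4-prenyl C1-ene-3-one
Product: 12 4α-methyl-4β-prenyl C1-ene-3-one
Conditions: LiN(iPr)2, THF–DMPU, −78 °C; MeI, −78 to 0 °C
Reagents that add atoms: iodomethane, CI
Why: Enolate alkylation that builds the C4 quaternary centre: in the nearly planar cross-conjugated dienolate both ring B carbons attached to ring A (C6 on C5, C9 on C10) lie on the β face, so iodomethane should enter from the convex α face, anti to the pseudoaxial C5–C6 bond, placing CH3 α (cis to H-5) and leaving the prenyl chain β.

**Step 10**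
Reactants: 12 4α-methyl-4β-prenyl C1-ene-3-one
Product: 13 4α-methyl-4β-prenyl 3-ketone (C1–C2 saturated)
Conditions: H2 (1 atm), RhCl(PPh3)3 (10 mol %), benzene–EtOH, rt
Reagents that add atoms: none
Why: Homogeneous hydrogenation with RhCl(PPh3)3 saturates the cis-disubstituted C1=C2 bond (as in the selective 1,2-reduction of steroidal 1,4-dien-3-ones) and leaves the trisubstituted prenyl alkene, the sulfonate and the ketal alone.

**Step 11**
Reactants: 13 4α-methyl-4β-prenyl 3-ketone
Product: 15 3β-alcohol bearing CH3-10 (4α-methyl; 4β-prenyl; C8 ketal), via hydroxy tosylate 14 (not isolated)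
Conditions: LiBH(s-Bu)3, THF, −78 to 0 °C; then LiBHEt3, THF, 65 °C
Reagents that add atoms: none
Why: Two hydride reductions in one flask: the bulky borohydride reaches the C3 carbonyl along the equatorial path from the α face because the axial β path is closed by axial C6, giving the axial 3β-alkoxide, and LiBHEt3 then displaces the neopentyl tosylate by SN2 (hindered-sulfonate reduction) to reveal CH3-10, the β-alkoxide and the α-CH2OTs being on opposite faces and unable to cyclise.

**Step 12**
Reactants: 15 3β-alcohol bearing CH3-10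
Product: 16 3β-(tert-butyldimethylsilyl) ether
Conditions: tBuMe2SiOTf, 2,6-lutidine, CH2Cl2, 0 °C to rt
Reagents that add atoms: tert-butyldimethylsilyl trifluoromethanesulfonate, CC(C)(C)[Si](C)(C)OS(=O)(=O)C(F)(F)F
Why: Silylation with the silyl triflate is strong enough for the hindered axial alcohol, and doing it before the side-chain alcohol exists keeps the two hydroxyl groups of the target differentiated.

**Step 13**
Reactants: 16 3β-silyl ether
Product: 17 8-ketone (3β-OTBS; 4α-methyl; 4β-prenyl; cis-decalin)
Conditions: pyridinium p-toluenesulfonate, acetone–H2O, 60 °C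
Reagents that add atoms: water, O
Why: Mild acid-catalysed ketal hydrolysis frees the C8 ketone, and the hindered silyl ether and the trisubstituted alkene tolerate the weak acid.

**Step 14**
Reactants: 17 8-ketone
Product: 18 C6-ene-8-one
Conditions: 2-iodoxybenzoic acid (IBX), DMSO, 65 °C
Reagents that add atoms: none
Why: IBX dehydrogenation of a ketone through its enol: C10 bears no hydrogen, so only the C6–C7 pair can be desaturated, and the new double bond removes the C7 protons that would otherwise win every enolisation.

**Step 15**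
Reactants: 19 dimethyl 3-oxopentanedioate
Product: 21 methyl 4-hydroxy-2-methyl-6-oxo-6H-pyran-3-carboxylate, via dimethyl 2-acetyl-3-oxopentanedioate 20 (not isolated)
Conditions: MgCl2, pyridine, AcCl, CH2Cl2, 0 °C to rt; then DBU, toluene, 110 °C; HCl work-up
Reagents that add atoms: acetyl chloride, CC(=O)Cl
Why: C-Acylation of the MgCl2 chelate of the β-keto diester, followed by base-induced lactonisation of the 3,5-dioxo ester (acetyl enol oxygen onto the remote ester), is the standard 4-hydroxy-2-pyranone synthesis and places CH3, CO2Me and OH as required.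

**Step 16**
Reactants: 18 C6-ene-8-one
Product: 24 9-methylene C6-ene-8-one, via Mannich base 22 (not isolated), via methiodide 23 (not isolated)
Conditions: LiN(iPr)2, THF, −78 °C; CH2=NMe2+ I−, −78 to 0 °C; MeI, Et2O–CH2Cl2, rt; aq NaHCO3, CH2Cl2, rt
Reagents that add atoms: dimethyl(methylidene)ammonium iodide, C=[N+](C)C.[I-]
Why: Kinetic α′-deprotonation of the enone can now occur only at C9, the Mannich reaction with the preformed iminium salt adds C11, and quaternisation with Hofmann-type elimination under bicarbonate gives the exocyclic enone, the base being too weak to epimerise C5 through the extended dienolate.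

**Step 17**
Reactants: 24 9-methylene C6-ene-8-one; 21 methyl 4-hydroxy-2-methyl-6-oxo-6H-pyran-3-carboxylate
Product: 25 9β-[(4-hydroxy-2-pyranon-3-yl)methyl] C6-ene-8-one
Conditions: Et3N (20 mol %), MeCN, rt
Reagents that add atoms: none
Why: Michael addition of the soft C3′ nucleophile of a 4-hydroxy-2-pyranone to the unhindered CH2 terminus of the exocyclic enone (faster than attack at C6) forms C11–C3′, and C9 is set by protonation of the resulting dienol from the α face, anti to the pseudoaxial C1, which is also the equatorial, thermodynamically preferred arrangement (CH2 β, H-9 α).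

**Step 18**
Reactants: 25 9β-[(4-hydroxy-2-pyranon-3-yl)methyl] C6-ene-8-one
Product: 26 9β-[(2-methoxy-4-pyranon-3-yl)methyl] C6-ene-8-one
Conditions: MeOTf, CH2Cl2, 0 °C to rt; aq NaHCO3 work-up
Reagents that add atoms: methyl trifluoromethanesulfonate, COS(=O)(=O)C(F)(F)F
Why: O-Methylation of the neutral 4-hydroxy-2-pyranone with a hard methylating agent occurs at the lactone carbonyl oxygen (the 4-OH is tied up in a hydrogen bond to the ester), and loss of the proton gives the 2-methoxy-4-pyranone, a known regioselective entry to such rings.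

**Step 19**
Reactants: 26 9β-[(2-methoxy-4-pyranon-3-yl)methyl] C6-ene-8-one
Product: 27 saturated 8-ketone carrying the pyranonylmethyl group
Conditions: H2 (1 atm), RhCl(PPh3)3 (10 mol %), benzene–EtOH, rt
Reagents that add atoms: none
Why: The same neutral RhCl(PPh3)3 hydrogenation removes the temporary cis-disubstituted C6=C7 bond, so C9 and C5 are not epimerised and the prenyl alkene and the tetrasubstituted pyranone double bonds remain.

**Step 20**
Reactants: 27 saturated 8-ketone
Product: 28 side-chain tertiary alcohol (4β-CH2CH2C(CH3)2OH)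
Conditions: Co(acac)2 (20 mol %), PhSiH3, O2 (1 atm), THF, rt
Reagents that add atoms: dioxygen, O=O
Why: Mukaiyama hydration: hydrogen-atom transfer from the hydride formed from Co(acac)2 and the silane to the electron-rich trisubstituted alkene gives the tertiary radical, which is trapped by O2 and reduced to the Markovnikov alcohol; it precedes the methylenation because a 1,1-disubstituted alkene would react as well.

**Step 21**
Reactants: 28 side-chain tertiary alcohol
Product: 29 8-methylene compound
Conditions: Zn, CH2Br2, TiCl4 (pre-aged reagent), THF–CH2Cl2, 0 °C to rt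
Reagents that add atoms: dibromomethane, BrCBr
Why: Lombardo methylenation: the non-basic reagent from Zn, CH2Br2 and TiCl4 converts hindered enolisable ketones into methylene compounds without epimerising C9 and does not attack esters, vinylogous esters or free tertiary alcohols.

**Step 22**
Reactants: 29 8-methylene compound
Product: 30 tertiary formate 3β-silyl ether
Conditions: acetic formic anhydride (preformed), pyridine, CH2Cl2, 0 °C to rt
Reagents that add atoms: acetic formic anhydride, CC(=O)OC=O
Why: Formylation with the mixed anhydride, which transfers its more electrophilic formyl group and is reactive enough for tertiary alcohols, meets a single free hydroxyl because O-3 is silylated.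

**Step 23**
Reactants: 30 tertiary formate 3β-silyl ether
Product: 31 CNP0292250.1 (target)
Conditions: HF·pyridine, pyridine, THF, 0 °C to rt
Reagents that add atoms: none
Why: Fluoride-induced desilylation under buffered, weakly acidic conditions cleaves the Si–O bond while the base-sensitive tertiary formate, the methyl ester, the 2-methoxypyranone and the exocyclic alkene persist.

**Compound list**
1 | 1,4-dioxaspiro[4.5]decan-7-one | O=C1CCCC2(C1)OCCO2 | starting material
2 | 1,4-dioxaspiro[4.5]dec-7-en-7-yl trifluoromethanesulfonate | O=S(=O)(OC1=CCCC2(C1)OCCO2)C(F)(F)F | intermediate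
3 | 1,4-dioxaspiro[4.5]dec-7-ene-7-carbaldehyde | O=CC1=CCCC2(C1)OCCO2 | intermediate
4 | but-3-en-2-one | CC(=O)C=C | starting material
5 | 2-(triisopropylsilyloxy)buta-1,3-diene | C=CC(=C)O[Si](C(C)C)(C(C)C)C(C)C | intermediate
6 | cis-fused cycloadduct, C2=C3 triisopropylsilyl enol ether, 10α-CHO, 5α-H, C8 ethylene ketal | O1CCOC12CC[C@H]3CC(O[Si](C(C)C)(C(C)C)C(C)C)=CC[C@@]3(C=O)C2 | intermediate
7 | cis-fused C1-ene-3-one, 10α-CHO, 5α-H, C8 ethylene ketal | O1CCOC12CC[C@H]3CC(=O)C=C[C@@]3(C=O)C2 | intermediate
8 | 10α-hydroxymethyl C1-ene-3-one, C8 ketal | O1CCOC12CC[C@H]3CC(=O)C=C[C@@]3(CO)C2 | intermediate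
9 | 10α-(tosyloxymethyl) C1-ene-3-one, C8 ketal | O1CCOC12CC[C@H]3CC(=O)C=C[C@@]3(COS(=O)(=O)c4ccc(C)cc4)C2 | intermediate
10 | prenyl bromide | CC(C)=CCBr | starting material
11 | 4-prenyl C1-ene-3-one (C4 epimers) | O1CCOC12CC[C@H]3C(CC=C(C)C)C(=O)C=C[C@@]3(COS(=O)(=O)c4ccc(C)cc4)C2 | intermediate
12 | 4α-methyl-4β-prenyl C1-ene-3-one | O1CCOC12CC[C@H]3[C@@](C)(CC=C(C)C)C(=O)C=C[C@@]3(COS(=O)(=O)c4ccc(C)cc4)C2 | intermediate
13 | 4α-methyl-4β-prenyl 3-ketone | O1CCOC12CC[C@H]3[C@@](C)(CC=C(C)C)C(=O)CC[C@@]3(COS(=O)(=O)c4ccc(C)cc4)C2 | intermediate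
14 | 3β-hydroxy 10α-(tosyloxymethyl) compound | O1CCOC12CC[C@H]3[C@@](C)(CC=C(C)C)[C@@H](O)CC[C@@]3(COS(=O)(=O)c4ccc(C)cc4)C2 | intermediate
15 | 3β-alcohol with 10α-methyl, C8 ketal | O1CCOC12CC[C@H]3[C@@](C)(CC=C(C)C)[C@@H](O)CC[C@@]3(C)C2 | intermediate
16 | 3β-(tert-butyldimethylsilyl) ether, C8 ketal | O1CCOC12CC[C@H]3[C@@](C)(CC=C(C)C)[C@@H](O[Si](C)(C)C(C)(C)C)CC[C@@]3(C)C2 | intermediate
17 | 8-ketone | O=C1CC[C@H]2[C@@](C)(CC=C(C)C)[C@@H](O[Si](C)(C)C(C)(C)C)CC[C@@]2(C)C1 | intermediate
18 | C6-ene-8-one | O=C1C=C[C@H]2[C@@](C)(CC=C(C)C)[C@@H](O[Si](C)(C)C(C)(C)C)CC[C@@]2(C)C1 | intermediate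
19 | dimethyl 3-oxopentanedioate | COC(=O)CC(=O)CC(=O)OC | starting material
20 | dimethyl 2-acetyl-3-oxopentanedioate | COC(=O)CC(=O)C(C(C)=O)C(=O)OC | intermediate
21 | methyl 4-hydroxy-2-methyl-6-oxo-6H-pyran-3-carboxylate | COC(=O)c1c(C)oc(=O)cc1O | intermediate
22 | 9-(dimethylaminomethyl) C6-ene-8-one (C9 epimers) | O=C1C=C[C@H]2[C@@](C)(CC=C(C)C)[C@@H](O[Si](C)(C)C(C)(C)C)CC[C@@]2(C)C1CN(C)C | intermediate
23 | trimethylammonium iodide of 22 | O=C1C=C[C@H]2[C@@](C)(CC=C(C)C)[C@@H](O[Si](C)(C)C(C)(C)C)CC[C@@]2(C)C1C[N+](C)(C)C.[I-] | intermediate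
24 | 9-methylene C6-ene-8-one | O=C1C=C[C@H]2[C@@](C)(CC=C(C)C)[C@@H](O[Si](C)(C)C(C)(C)C)CC[C@@]2(C)C1=C | intermediate
25 | 9β-[(4-hydroxy-5-methoxycarbonyl-6-methyl-2-oxo-2H-pyran-3-yl)methyl] C6-ene-8-one | O=C1C=C[C@H]2[C@@](C)(CC=C(C)C)[C@@H](O[Si](C)(C)C(C)(C)C)CC[C@@]2(C)[C@H]1Cc1c(O)c(C(=O)OC)c(C)oc1=O | intermediate
26 | 9β-[(2-methoxy-5-methoxycarbonyl-6-methyl-4-oxo-4H-pyran-3-yl)methyl] C6-ene-8-one | O=C1C=C[C@H]2[C@@](C)(CC=C(C)C)[C@@H](O[Si](C)(C)C(C)(C)C)CC[C@@]2(C)[C@H]1Cc1c(OC)oc(C)c(C(=O)OC)c1=O | intermediate
27 | saturated 8-ketone with 9β-pyranonylmethyl group | O=C1CC[C@H]2[C@@](C)(CC=C(C)C)[C@@H](O[Si](C)(C)C(C)(C)C)CC[C@@]2(C)[C@H]1Cc1c(OC)oc(C)c(C(=O)OC)c1=O | intermediate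
28 | side-chain tertiary alcohol | O=C1CC[C@H]2[C@@](C)(CCC(C)(C)O)[C@@H](O[Si](C)(C)C(C)(C)C)CC[C@@]2(C)[C@H]1Cc1c(OC)oc(C)c(C(=O)OC)c1=O | intermediate
29 | 8-methylene compound | C=C1CC[C@H]2[C@@](C)(CCC(C)(C)O)[C@@H](O[Si](C)(C)C(C)(C)C)CC[C@@]2(C)[C@H]1Cc1c(OC)oc(C)c(C(=O)OC)c1=O | intermediate
30 | tertiary formate 3β-silyl ether | C=C1CC[C@H]2[C@@](C)(CCC(C)(C)OC=O)[C@@H](O[Si](C)(C)C(C)(C)C)CC[C@@]2(C)[C@H]1Cc1c(OC)oc(C)c(C(=O)OC)c1=O | intermediate
31 | CNP0292250.1, (3S,4R,5R,9S,10S) in drimane-type numbering | C=C1CC[C@H]2[C@@](C)(CCC(C)(C)OC=O)[C@@H](O)CC[C@@]2(C)[C@H]1Cc1c(OC)oc(C)c(C(=O)OC)c1=O | target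

Total step count: 23.
Longest linear sequence: 21 steps (1 to 31 through steps 1, 2, 4–14 and 16–23). Steps 3 and 15 are side branches.

**Steps most likely to fail**

**Step 4.**
- What may go wrong: the silyl enol ether terminus may attack the activated formyl carbon or a Lewis-acid-opened ketal instead of C5. The trisubstituted dienophile may add too slowly at low temperature. The two enal faces may be poorly discriminated.
- Fallback (from 3, rejoining at 9): 3 is heated without any Lewis acid with commercial (E)-1-methoxy-3-(trimethylsilyloxy)buta-1,3-diene (toluene, sealed tube, 150 °C). Under these conditions addition to C=O does not compete, and this should give the racemic methoxy silyl enol ether cycloadduct F1.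
- Dilute HCl in THF then expels methanol to give the racemic enone aldehyde F2, so no oxidation step is needed.
- Reduction and tosylation as in steps 6 and 7 lead through the racemic alcohol F3 to the racemic tosylate F4. Its enantiomers are separated by preparative chromatography on a chiral stationary phase.

**Step 9.**
- What may go wrong: facial selectivity may be poor because the axial CH2OTs group also shields the α face. Deprotonation of the hindered C4–H may be slow, or O-methylation may intervene.
- Fallback (from 9, rejoining at 12): the order of the two alkylations is inverted and the quaternary centre is set under catalyst control. Methylation (LiN(iPr)2, MeI) gives the 4-methyl enone F5.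
- KN(SiMe3)2 and allyl chloroformate then give the allyl dienol carbonate F6.
- Decarboxylative asymmetric allylic alkylation (Pd2(dba)3 and the t-Bu-PHOX enantiomer that delivers allyl to the β face) gives the 4α-methyl-4β-allyl enone F7.
- Cross-metathesis with 2-methylbut-2-ene (second-generation Grubbs catalyst) converts allyl into prenyl.

**Step 11.**
- What may go wrong: hydride may attack sulfur, with S–O cleavage back to the alcohol. A ketal oxygen may participate, or no displacement may occur at the neopentyl carbon.
- Fallback (from 13, rejoining at 16): the ionic displacement is replaced by a radical dehalogenation, which is safe now that C1=C2 is saturated. LiBH(s-Bu)3 alone gives 14, which is isolated and silylated (tBuMe2SiOTf, 2,6-lutidine) to the silyl ether tosylate F8.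
- Sodium naphthalenide (NaC10H8) cleaves the S–O bond to give the neopentyl alcohol F9.
- I2, PPh3 and imidazole in hot toluene give the neopentyl iodide F10.
- Bu3SnH with AIBN reduces the C–I bond.

**Further compounds**
F1 | step 4 | racemic cycloadduct with 1-methoxy group and C2=C3 trimethylsilyl enol ether (cis-fused, C1 epimers) | O1CCOC12CC[C@H]3CC(O[Si](C)(C)C)=CC(OC)[C@@]3(C=O)C2.O1CCOC12CC[C@@H]3CC(O[Si](C)(C)C)=CC(OC)[C@]3(C=O)C2
F2 | step 4 | racemic cis-fused enone aldehyde | O1CCOC12CC[C@H]3CC(=O)C=C[C@@]3(C=O)C2.O1CCOC12CC[C@@H]3CC(=O)C=C[C@]3(C=O)C2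
F3 | step 4 | racemic 10-hydroxymethyl enone | O1CCOC12CC[C@H]3CC(=O)C=C[C@@]3(CO)C2.O1CCOC12CC[C@@H]3CC(=O)C=C[C@]3(CO)C2
F4 | step 4 | racemic 10-(tosyloxymethyl) enone | O1CCOC12CC[C@H]3CC(=O)C=C[C@@]3(COS(=O)(=O)c4ccc(C)cc4)C2.O1CCOC12CC[C@@H]3CC(=O)C=C[C@]3(COS(=O)(=O)c4ccc(C)cc4)C2
F5 | step 9 | 4-methyl C1-ene-3-one (C4 epimers) | O1CCOC12CC[C@H]3C(C)C(=O)C=C[C@@]3(COS(=O)(=O)c4ccc(C)cc4)C2
F6 | step 9 | allyl dienol carbonate of F5 | O1CCOC12CC[C@H]3C(C)=C(OC(=O)OCC=C)C=C[C@@]3(COS(=O)(=O)c4ccc(C)cc4)C2
F7 | step 9 | 4α-methyl-4β-allyl C1-ene-3-one | O1CCOC12CC[C@H]3[C@@](C)(CC=C)C(=O)C=C[C@@]3(COS(=O)(=O)c4ccc(C)cc4)C2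
F8 | step 11 | 3β-silyl ether of 14 | O1CCOC12CC[C@H]3[C@@](C)(CC=C(C)C)[C@@H](O[Si](C)(C)C(C)(C)C)CC[C@@]3(COS(=O)(=O)c4ccc(C)cc4)C2
F9 | step 11 | 10α-hydroxymethyl 3β-silyl ether | O1CCOC12CC[C@H]3[C@@](C)(CC=C(C)C)[C@@H](O[Si](C)(C)C(C)(C)C)CC[C@@]3(CO)C2
F10 | step 11 | 10α-iodomethyl 3β-silyl ether | O1CCOC12CC[C@H]3[C@@](C)(CC=C(C)C)[C@@H](O[Si](C)(C)C(C)(C)C)CC[C@@]3(CI)C2
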